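A count of G against E and L by the equations says nothing about time, and delta's small surplus of G is the trap: it can still leave E unconverted when the run ends.

    E + D ⇌ E.D (K1 = 32 M⁻¹, k1 = 70200 M⁻¹ h⁻¹)
    G + E.D ⇌ G.E.D (K2 = 4.79 M⁻¹, k2 = 1.66 × 10⁵ M⁻¹ h⁻¹)
    G.E.D → D + Z (k3 = 556 h⁻¹)
    G + L → G.L (k4 = 36.8 M⁻¹ h⁻¹)

| setting | delta | eta | theta | gamma |
|---|---|---|---|---|
| E | 0.10 M | 0.10 M | 0.10 M | 0.10 M |
| G | 0.120 M | 0.400 M | 1.00 M | 3.00 M |
| L | 2.00 mM | 2.00 mM | 2.00 mM | 2.00 mM |
| D | 36 µM | 36 µM | 36 µM | 36 µM |
| time | 50 h | 50 h | 50 h | 50 h |

1. amount of Z at the end, in percent of the E charged for delta, eta, theta, gamma, in this order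
2. the shape of the row from first to last (rises, then falls / falls, then rises / falls all the way / hardly changes / rises all the way)

- a step back or a flat step of under half a point counts as no turn
- "hardly changes" means that all values lie within two and a half points (for a concentration: within two and a half percent of the largest)
- run time (delta): 50 h

The decision for the next run is how much G to charge, with E, D and L left as they are. It hangs on the surplus s, the G that remains after the charges of E and L are taken off: delta has s = 0.0180 M, eta 0.298 M.

G.E.D falls back to G + E.D at 34700 h⁻¹ and E.D loses E at 2190 h⁻¹, while G.E.D goes on to D + Z at k_c = 556 h⁻¹, slower than either. This reckoning takes that last step as the rate-limiting step and holds both bindings at equilibrium. With K_E and K_G the equilibrium constants for binding E and G, the catalyst divides among D, E.D and G.E.D as 1 : K_E[E] : K_E K_G[E][G]. Write C for the catalyst charge and κ = k_c C K_E K_G = 3.07 M⁻¹ h⁻¹. With [G] = [E] + s, E then falls at κ[E]([E] + s) divided by the sum of those terms.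

The carried quantity is the tail time τ = 1/(κs), the time in which E falls by a factor e once E is small beside s and the catalyst stands mostly as free D: 18.1 h for delta. The lifetime of L against G in delta, 0.226 h, is much shorter than this, so the charge of L comes off G from the start.

Integration adds a crowding time t_c, spent while E.D and G.E.D hold the catalyst: 24.6 h for delta, with the remainder neglected inside it. For the rest of the run the tail law applies. Delta's 50 h then leaves 4.74 mM of E by this reckoning, so Z stands at a fraction 0.953 of the E charged.

Eta has a tail time of 1.09 h, far shorter than delta's, and a crowding time of 8.01 h. Its remainder 1.60 × 10⁻¹⁸ M gives Z at a fraction 1.00. Theta and gamma have surpluses of 0.898 M and 2.90 M, with tail times of 0.363 h and 0.112 h, and the same reckoning gives fractions 1.00 and 1.00. The reckoning therefore charges eta's G for the next run and expects a row that rises all the way.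

The forecast reads 95.4 %, 100 %, 100 %, 100 %, rises all the way, holding that delta “leaves a slow tail that stops just short of completion”. The simulation gives 95.5 %, 100 %, 100 %, 100 %, rises all the way.

Delta ends with 4.53 % of its E unconverted in part because G.E.D falls back to G + E.D, the backward run that puts K_G into κ and stretches τ to 18.1 h. With that backward run taken away, delta reaches 100 % of Z, against 95.5 % with it. The rise of the row from delta to gamma, 4.5 percentage points, is in part owed to the same backward run, and without it that rise is 0 points. Eta's tail time of 1.09 h fits 45.9 times into the run, and eta ends with Z at 100 %.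

The numbers stand for no real mixture.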